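**Strategy.** Ring A is disconnected at C4a–C5 and C8–C8a. This leaves an already assembled 3-aryl-4-pyranone (rings B and C) and a four-carbon diene. The feature exploited is the contiguous array 5-OH, 6-prenyl, 7-OMe, 8-H on ring A. It is the substituent sequence of a butadiene oxygenated at C1 and C3 and prenylated at C2, while O1 already sits on C8a. In one operation, [4+2] addition to the doubly activated C4a=C8a bond, departure of the sulfur group and collapse of the C5 ketal close and aromatise ring A with every position defined. The precursor is a bis-MOM-protected 3-(2,4-dihydroxyphenyl)-4-pyranone carrying a phenylsulfinyl group on the future C4a.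

Key step: step 8

Remarks on the chemistry:
- Sulfur is carried at the sulfoxide level: in the cycloadduct, 8a-H is only β to the carbonyl groups, is not acidic and lies cis to sulfur, so only a group with a built-in base (S–O) can leave, by thermal syn elimination; a sulfone there would need an E1cB or anti-E2 path that the adduct does not offer, and base would open ring C instead.
- The target has no stereocentre; every stereocentre met on the way (carbon or sulfur) is racemic and is erased.
- The ketene acetal geometry of the diene is drawn E; either isomer serves, because that carbon ends as an sp2 ring atom.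

**Step 1**
Reactants: 1 methyl acetoacetate; 2 prenyl bromide
Product: 3 methyl 2-acetyl-5-methylhex-4-enoate (racemic)
Conditions: K2CO3, acetone, reflux (1 in slight excess)
Reagents that add atoms: none
Why: Acetoacetic ester alkylation, in which the stabilised enolate of 1 displaces the primary allylic bromide by SN2 at carbon, the slight excess of 1 suppresses double alkylation, and the new C2 stereocentre is racemic and disappears in step 2.

**Step 2**
Reactants: 3 methyl 2-acetyl-5-methylhex-4-enoate
Product: 4 methyl (2E)-3-methoxy-2-(3-methylbut-2-enyl)but-2-enoate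
Conditions: HC(OMe)3, MeOH, cat. TsOH·H2O, 50 °C; NaOMe quench; distil
Reagents that add atoms: trimethyl orthoformate, COC(OC)OC
Why: Acid-catalysed ketalisation with the orthoester as water scavenger, followed by loss of methanol on distillation (enol ether formation), is the standard entry to 3-methoxy-2-alkylcrotonates, the dilute sulfonic acid should not add methanol to the prenyl alkene, and any Z or β,γ isomer converges on the same dienolate in step 3.

**Step 3**
Reactants: 4 methyl (2E)-3-methoxy-2-(3-methylbut-2-enyl)but-2-enoate
Product: 5 (1E)-1,3-dimethoxy-2-(3-methylbut-2-enyl)-1-(trimethylsilyloxy)buta-1,3-diene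
Conditions: LiN(i-Pr)2, THF, −78 °C; Me3SiCl, −78 °C → rt; pentane, filter, distil; use at once
Reagents that add atoms: chlorotrimethylsilane, C[Si](C)(C)Cl
Why: Kinetic γ-deprotonation of the vinylogous carbonate-type ester gives the extended lithium enolate, which the hard chlorosilane traps on oxygen (O-silylation to a vinylketene silyl acetal), as is known for the 2-methyl analogue.

**Step 4**
Reactants: 6 2,4-dihydroxyphenylacetic acid
Product: 7 methyl 2,4-dihydroxyphenylacetate
Conditions: MeOH, cat. H2SO4, reflux
Reagents that add atoms: methanol, CO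
Why: Fischer esterification, in which any benzofuran-2(3H)-one formed by lactonisation of the 2-hydroxy acid is reopened by methanol under the same conditions.

**Step 5**
Reactants: 7 methyl 2,4-dihydroxyphenylacetate
Product: 8 methyl 2-[2,4-bis(methoxymethoxy)phenyl]acetate
Conditions: MOMCl, i-Pr2NEt, CH2Cl2, 0 °C → rt
Reagents that add atoms: chloromethyl methyl ether, COCCl
Why: Williamson-type O-alkylation of both phenols by the very reactive chloromethyl ether under a non-nucleophilic amine base, which is mild enough to avoid attack of the 2-phenoxide on the neighbouring ester.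

**Step 6**
Reactants: 8 methyl 2-[2,4-bis(methoxymethoxy)phenyl]acetate; 9 methyl phenyl sulfoxide (racemic)
Product: 10 1-[2,4-bis(methoxymethoxy)phenyl]-3-(phenylsulfinyl)propan-2-one (racemic at sulfur)
Conditions: 9 (2.2 equiv), LiN(i-Pr)2 (2.2 equiv), THF, −78 °C; add 8, −78 → 0 °C; aq NH4Cl
Reagents that add atoms: none
Why: Claisen-type acylation of an α-sulfinyl carbanion by an ester (the classical β-keto sulfoxide synthesis), run with two equivalents of carbanion because the product is deprotonated at once, which also shields the new ketone from a second addition.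

**Step 7**
Reactants: 10 1-[2,4-bis(methoxymethoxy)phenyl]-3-(phenylsulfinyl)propan-2-one
Product: 12 3-[2,4-bis(methoxymethoxy)phenyl]-5-(phenylsulfinyl)-4H-pyran-4-one, via bis(enaminone) 11 (not isolated)
Conditions: Me2NCH(OMe)2 (6 equiv), toluene, rt → 105 °C; evaporate; AcOH–THF–H2O, 45 °C
Reagents that add atoms: N,N-dimethylformamide dimethyl acetal, COC(OC)N(C)C; water, O
Why: Double aminomethylenation of a ketone flanked by two active methylene groups, followed by hydrolytic ring closure, is the known route to 3,5-disubstituted 4-pyranones: water replaces one dimethylamino group, the resulting enol displaces the other by addition–elimination, and acetic acid keeps the released amine protonated while leaving aryl MOM ethers intact.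

**Step 8**
Reactants: 12 3-[2,4-bis(methoxymethoxy)phenyl]-5-(phenylsulfinyl)-4H-pyran-4-one; 5 (1E)-1,3-dimethoxy-2-(3-methylbut-2-enyl)-1-(trimethylsilyloxy)buta-1,3-diene
Product: 15 7-O-methylluteone 2',4'-bis(methoxymethyl) ether, via cis-fused cycloadduct 13 (not isolated), via 5,8-dihydrochromenone ketal 14 (not isolated)
Conditions: 5 (2.5 equiv), toluene, rt → 80 °C; then cat. PPTS, MeOH, rt
Reagents that add atoms: none
Why: Proposed new method: the electron-rich CH2 terminus of 5 bonds to C8a, the carbon β to both the ketone and the sulfinyl group of 12, and the ketene acetal carbon bonds to C4a, either in concert or as a Mukaiyama–Michael/Claisen pair, so ring A closes in an intermolecular [4+2] mode through C8–C8a and C4a–C5. Suprafacial addition leaves the sulfinyl group and 8a-H cis in 13, the geometry required for a five-centre thermal syn elimination of PhSOH, which restores C4a=C8a (14) without any base. Acid-assisted loss of methanol from the C5 ketal, loss of one 8-H and methanolysis of the aryl silyl ether should then give the chelated 5-OH phenol. The closest known reaction types are the tandem Diels–Alder/sulfoxide pyrolysis of sulfinylquinones, the addition–elimination chemistry of 3-sulfinylchromones and the benzannulation of haloquinones with 1-alkoxy-1-silyloxydienes, whereas a monocyclic 4-pyranone has not been used in this way. The transient stereocentres (C4a, C8a, C5, S) are all destroyed, so nothing is needed beyond the cis relation that the cycloaddition itself enforces. Site and orientation selectivity rest on the substrates: only C4a=C8a carries two acceptors, C2=C3 is shielded and deactivated by the electron-rich aryl group, and the two donor oxygens polarise the diene toward its CH2 end.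

**Step 9**
Reactants: 15 7-O-methylluteone 2',4'-bis(methoxymethyl) ether
Product: 16 7-O-methylluteone
Conditions: 3 M aq HCl, MeOH, 45 °C
Reagents that add atoms: none
Why: Acid-catalysed acetal exchange (methanolysis of aryl MOM ethers) is routine on prenylated polyphenols, and because O7 is methylated and 5-OH is held in a hydrogen bond to C4=O, acid-induced chroman formation with the prenyl group should stay slow under these dilute conditions.

**Compound list**
1 | methyl acetoacetate | COC(=O)CC(C)=O | starting material
2 | prenyl bromide (1-bromo-3-methylbut-2-ene) | CC(C)=CCBr | starting material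
3 | methyl 2-acetyl-5-methylhex-4-enoate (racemic) | COC(=O)C(CC=C(C)C)C(C)=O | intermediate
4 | methyl (2E)-3-methoxy-2-(3-methylbut-2-enyl)but-2-enoate | CO/C(C)=C(\CC=C(C)C)C(=O)OC | intermediate
5 | (1E)-1,3-dimethoxy-2-(3-methylbut-2-enyl)-1-(trimethylsilyloxy)buta-1,3-diene | C=C(OC)/C(CC=C(C)C)=C(\OC)O[Si](C)(C)C | intermediate
6 | 2,4-dihydroxyphenylacetic acid | OC(=O)Cc1ccc(O)cc1O | starting material
7 | methyl 2,4-dihydroxyphenylacetate | COC(=O)Cc1ccc(O)cc1O | intermediate
8 | methyl 2-[2,4-bis(methoxymethoxy)phenyl]acetate | COCOc1ccc(CC(=O)OC)c(OCOC)c1 | intermediate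
9 | methyl phenyl sulfoxide (racemic) | CS(=O)c1ccccc1 | starting material
10 | 1-[2,4-bis(methoxymethoxy)phenyl]-3-(phenylsulfinyl)propan-2-one (racemic at S) | COCOc1ccc(CC(=O)CS(=O)c2ccccc2)c(OCOC)c1 | intermediate
11 | 2-[2,4-bis(methoxymethoxy)phenyl]-1,5-bis(dimethylamino)-4-(phenylsulfinyl)penta-1,4-dien-3-one (push–pull alkenes, geometry labile) | COCOc1ccc(C(=CN(C)C)C(=O)C(=CN(C)C)S(=O)c2ccccc2)c(OCOC)c1 | intermediate
12 | 3-[2,4-bis(methoxymethoxy)phenyl]-5-(phenylsulfinyl)-4H-pyran-4-one (racemic at S) | COCOc1ccc(-c2cocc(S(=O)c3ccccc3)c2=O)c(OCOC)c1 | intermediate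
13 | 3-[2,4-bis(methoxymethoxy)phenyl]-5,7-dimethoxy-6-(3-methylbut-2-enyl)-4a-(phenylsulfinyl)-5-(trimethylsilyloxy)-4a,5,8,8a-tetrahydrochromen-4-one (racemic, S-substituent and 8a-H cis, mixture at C5 and S) | COCOc1ccc(C2=CO[C@H]3CC(OC)=C(CC=C(C)C)C(OC)(O[Si](C)(C)C)[C@@]3(S(=O)c4ccccc4)C2=O)c(OCOC)c1 | intermediate
14 | 3-[2,4-bis(methoxymethoxy)phenyl]-5,7-dimethoxy-6-(3-methylbut-2-enyl)-5-(trimethylsilyloxy)-5,8-dihydrochromen-4-one (racemic) | COCOc1ccc(-c2coc3c(c2=O)C(OC)(O[Si](C)(C)C)C(CC=C(C)C)=C(OC)C3)c(OCOC)c1 | intermediate
15 | 7-O-methylluteone 2',4'-bis(methoxymethyl) ether | COCOc1ccc(-c2coc3cc(OC)c(CC=C(C)C)c(O)c3c2=O)c(OCOC)c1 | intermediate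
16 | 7-O-methylluteone | COc1cc2occ(-c3ccc(O)cc3O)c(=O)c2c(O)c1CC=C(C)C | target

**Total step count:** 9.
**Longest linear sequence:** 6 steps (6 → 7 → 8 → 10 → 12 → 15 → 16).

**Steps most likely to fail**

1. **Step 8.** Several things may go wrong.
   - The cycloaddition may be too slow, so that the diene hydrolyses or isomerises first.
   - The reaction may stop after the first C–C bond. Ring C may then open by retro-oxa-Michael cleavage, or the sulfoxide may leave before the second bond forms.
   - Silicon may transfer to the sulfinyl oxygen.
   - Aromatisation may proceed with loss of silanol instead of methanol, which would leave O5 methylated.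

   The fallback uses known chemistry: ring C is closed last and the C6 side chain is delivered by a sigmatropic shift. It sets out from 8 and comes back at 15. Ester 8 is converted with MeNH(OMe)·HCl and i-PrMgCl (THF, −20 °C) into N-methoxy-N-methyl-2-[2,4-bis(methoxymethoxy)phenyl]acetamide F1. Commercial 5-methoxyresorcinol is protected (MOMCl, i-Pr2NEt) as 1-methoxy-3,5-bis(methoxymethoxy)benzene F2. This is lithiated with n-BuLi between the two MOM ethers (directed ortho-metalation) and acylated with F1 at −78 °C to give 1-[4-methoxy-2,6-bis(methoxymethoxy)phenyl]-2-[2,4-bis(methoxymethoxy)phenyl]ethanone F3. Heating with Me2NCH(OMe)2 gives 3-(dimethylamino)-1-[4-methoxy-2,6-bis(methoxymethoxy)phenyl]-2-[2,4-bis(methoxymethoxy)phenyl]prop-2-en-1-one F4. Brief treatment with dilute HCl in MeOH at 0 °C to rt should remove the two ketone-conjugated MOM groups first, because they release the more acidic, hydrogen-bonded phenols. The same treatment closes ring C (classical deoxybenzoin route) to 5-hydroxy-7-methoxy-2',4'-bis(methoxymethoxy)isoflavone F5. Ring A is symmetric up to this point, so no regiochemical question arises. O-Allylation (allyl bromide, K2CO3, DMF, 60 °C) gives 5-allyloxy-7-methoxy-2',4'-bis(methoxymethoxy)isoflavone F6. Its aromatic Claisen rearrangement (N,N-diethylaniline, 190 °C) has only C6 as a free ortho position and should give 6-allyl-5-hydroxy-7-methoxy-2',4'-bis(methoxymethoxy)isoflavone F7. Cross-metathesis with 2-methylbut-2-ene (second-generation Grubbs catalyst, CH2Cl2, 40 °C) turns the allyl group into prenyl and gives 15.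

2. **Step 7.** The second condensation at the electron-rich benzylic CH2 may stall. Released amine or water may add back to the electrophilic pyranone and open it during hydrolysis. A MOM group may also be lost in the acidic phase. The fallback sets out from 10 and comes back at 12. The dianion of 10 (LiN(i-Pr)2, 2.2 equiv, THF, −78 → 0 °C) is formylated with ethyl formate at its more basic benzylic terminus (terminal acylation of a β-keto sulfoxide dianion). This gives 2-[2,4-bis(methoxymethoxy)phenyl]-3-oxo-4-(phenylsulfinyl)butanal F8, present as its enol. One equivalent of Me2NCH(OMe)2 at rt then condenses at the remaining, highly acidic S–CH2–CO group. The enol oxygen displaces dimethylamine and closes the ring to 12, with neither prolonged heating nor aqueous acid.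

3. **Step 6.** Proton transfer from the arylacetate CH2 to the lithiated sulfoxide may outrun acyl substitution, returning starting ester or leading to self-condensation. The fallback sets out from 8 and comes back at 10. Ester 8 is reduced with i-Bu2AlH (toluene, −78 °C) to 2-[2,4-bis(methoxymethoxy)phenyl]acetaldehyde F9. Lithiated 9 adds at −78 °C, where carbonyl addition to an aldehyde is much faster than enolisation, to give 1-[2,4-bis(methoxymethoxy)phenyl]-3-(phenylsulfinyl)propan-2-ol F10 as a mixture of diastereomers. Oxidation with Dess–Martin periodinane (CH2Cl2, NaHCO3, rt) gives 10.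

**Further compounds**
F1 | step 8 | N-methoxy-N-methyl-2-[2,4-bis(methoxymethoxy)phenyl]acetamide | COCOc1ccc(CC(=O)N(C)OC)c(OCOC)c1
F2 | step 8 | 1-methoxy-3,5-bis(methoxymethoxy)benzene | COCOc1cc(OC)cc(OCOC)c1
F3 | step 8 | 1-[4-methoxy-2,6-bis(methoxymethoxy)phenyl]-2-[2,4-bis(methoxymethoxy)phenyl]ethanone | COCOc1ccc(CC(=O)c2c(OCOC)cc(OC)cc2OCOC)c(OCOC)c1
F4 | step 8 | 3-(dimethylamino)-1-[4-methoxy-2,6-bis(methoxymethoxy)phenyl]-2-[2,4-bis(methoxymethoxy)phenyl]prop-2-en-1-one | COCOc1ccc(C(=CN(C)C)C(=O)c2c(OCOC)cc(OC)cc2OCOC)c(OCOC)c1
F5 | step 8 | 5-hydroxy-7-methoxy-2',4'-bis(methoxymethoxy)isoflavone | COCOc1ccc(-c2coc3cc(OC)cc(O)c3c2=O)c(OCOC)c1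
F6 | step 8 | 5-allyloxy-7-methoxy-2',4'-bis(methoxymethoxy)isoflavone | C=CCOc1cc(OC)cc2occ(-c3ccc(OCOC)cc3OCOC)c(=O)c12
F7 | step 8 | 6-allyl-5-hydroxy-7-methoxy-2',4'-bis(methoxymethoxy)isoflavone | C=CCc1c(OC)cc2occ(-c3ccc(OCOC)cc3OCOC)c(=O)c2c1O
F8 | step 7 | 2-[2,4-bis(methoxymethoxy)phenyl]-3-oxo-4-(phenylsulfinyl)butanal | COCOc1ccc(C(C=O)C(=O)CS(=O)c2ccccc2)c(OCOC)c1
F9 | step 6 | 2-[2,4-bis(methoxymethoxy)phenyl]acetaldehyde | COCOc1ccc(CC=O)c(OCOC)c1
F10 | step 6 | 1-[2,4-bis(methoxymethoxy)phenyl]-3-(phenylsulfinyl)propan-2-ol | COCOc1ccc(CC(O)CS(=O)c2ccccc2)c(OCOC)c1
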